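The target is a labdane: rings A and B form a trans-decalin whose C4 gem-dimethyl carbon, C10 angular methyl, C9 side chain and C8 tertiary carbinol map one-to-one onto the branch points of an all-E geranylgeranyl chain. The route rests on disconnecting C4–C5 and C9–C10 together. One protonation-initiated cation–olefin bicyclization of acyclic geranylgeranyl diphosphate, catalysed by a labd-13-en-8-ol diphosphate synthase, closes both rings, sets C5, C8, C9 and C10 and installs the 8α-hydroxyl by water capture. The precursor is an achiral tetraene whose allylic diphosphate keeps the 13E-alkene out of the cascade. Dephosphorylation and selective acetylation finish the synthesis.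

Key step: step 3

Remark: the cyclase of step 3 is the plastid-signal-truncated labd-13-en-8-ol diphosphate synthase of Salvia sclarea, assumed accessible by routine expression in Escherichia coli; it is a catalyst and supplies no atoms, and labdane numbering (C1–C20) is used for all cyclized compounds.

Step 1
Reactants: 1 (2E,6E,10E)-geranylgeraniol
Product: 2 (2E,6E,10E)-geranylgeranyl chloride
Conditions: NCS, Me2S, CH2Cl2, −40 °C to 0 °C
Reagents that add atoms: N-chlorosuccinimide, ClN1C(=O)CCC1=O
Why: Corey–Kim chlorination: the alkoxysulfonium salt formed from 1 and Me2S/NCS is displaced by chloride at the primary allylic carbon (SN2) under cold, non-acidic conditions, which should keep all four alkenes and the 2E geometry intact.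

Step 2
Reactants: 2 (2E,6E,10E)-geranylgeranyl chloride
Product: 4 tris(ammonium) (2E,6E,10E)-geranylgeranyl diphosphate, via tetrabutylammonium geranylgeranyl diphosphate 3 (not isolated)
Conditions: (n-Bu4N)3HP2O7, MeCN, 20 °C; then sulfonic acid cation-exchange resin (ammonium form), aq NH4HCO3/i-PrOH; cellulose chromatography
Reagents that add atoms: tris(tetrabutylammonium) hydrogen diphosphate, CCCC[N+](CCCC)(CCCC)CCCC.CCCC[N+](CCCC)(CCCC)CCCC.CCCC[N+](CCCC)(CCCC)CCCC.OP(=O)([O-])OP(=O)([O-])[O-]; ammonium hydrogencarbonate, [NH4+].OC(=O)[O-]
Why: SN2 displacement of the primary allylic chloride by the acetonitrile-soluble, weakly basic diphosphate salt (direct diphosphorylation of an allylic halide), followed by cation exchange to the ammonium form, should give the enzyme substrate with no change at any alkene.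

Step 3
Reactants: 4 tris(ammonium) (2E,6E,10E)-geranylgeranyl diphosphate
Product: 6 (13E)-labd-13-ene-8α,15-diol, via copal-8-ol diphosphate 5 (not isolated)
Conditions: recombinant Salvia sclarea labd-13-en-8-ol diphosphate synthase (class 2 diterpene synthase), HEPES buffer pH 7.2, MgCl2, dithiothreitol, 10% glycerol, 30 °C, 4 added in portions; then calf intestinal alkaline phosphatase, pH 8.5, 37 °C; EtOAc extraction
Reagents that add atoms: water, O
Why: The class 2 diterpene synthase protonates the terminal alkene of chair–chair-folded all-E 4 at C3 (numbering of the product skeleton) with its aspartate general acid, the C4 cation is attacked by C5 of the C5=C10 alkene (C4–C5 bond, ring A), the new C10 cation by C9 of the C8=C9 alkene (C9–C10 bond, ring B), and the C8 cation is quenched by an active-site water to give 5, whose diphosphate the phosphatase then hydrolyses at phosphorus. The closest known reaction type is the protonation-initiated cation–olefin polycyclization (Stork–Eschenmoser) in its enzymatic form, and this conversion of 4 is the native reaction of labd-13-en-8-ol diphosphate synthases. Rings A and B each close in the 6-endo-trig mode onto a trisubstituted E-alkene with Markovnikov orientation. The relative configuration of C5, C10, C9 and C8 follows from antiperiplanar addition across the two E-alkenes in the chair–chair fold (trans ring fusion, equatorial side chain at C9, equatorial 8α-hydroxyl from water attack anti to the C9–C10 bond), and the absolute 5S,8R,9R,10S sense is imposed by the enzyme pocket, which selects one enantiomeric fold. The step needs arrest at the bicyclic stage with hydration instead of proton loss, which is secured by the electron-poor C13=C14 alkene next to the diphosphate (it does not attack the C8 cation and keeps its E geometry) and by the water that this synthase family positions over the α-face of C8.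

Step 4
Reactants: 6 (13E)-labd-13-ene-8α,15-diol
Product: 7 (13E)-8α-hydroxylabd-13-en-15-yl acetate (the target)
Conditions: Ac2O (1.1 equiv), pyridine, CH2Cl2, 0 °C to 20 °C
Reagents that add atoms: acetic anhydride, CC(=O)OC(C)=O
Why: Nucleophilic acyl substitution (O-acetylation) with Ac2O/pyridine without an acyl-transfer catalyst should take place only at the unhindered primary allylic alcohol, the tertiary C8 hydroxyl flanked by axial methyl groups staying free, and no stereocenter is touched.

Compound list
1 | (2E,6E,10E)-geranylgeraniol, (2E,6E,10E)-3,7,11,15-tetramethylhexadeca-2,6,10,14-tetraen-1-ol | CC(C)=CCC/C(C)=C/CC/C(C)=C/CC/C(C)=C/CO | starting material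
2 | (2E,6E,10E)-geranylgeranyl chloride, (2E,6E,10E)-1-chloro-3,7,11,15-tetramethylhexadeca-2,6,10,14-tetraene | CC(C)=CCC/C(C)=C/CC/C(C)=C/CC/C(C)=C/CCl | intermediate
3 | tetrabutylammonium geranylgeranyl diphosphate, the bis(tetrabutylammonium) salt of (2E,6E,10E)-geranylgeranyl hydrogen diphosphate (not isolated) | CC(C)=CCC/C(C)=C/CC/C(C)=C/CC/C(C)=C/COP(=O)([O-])OP(=O)(O)[O-].CCCC[N+](CCCC)(CCCC)CCCC.CCCC[N+](CCCC)(CCCC)CCCC | intermediate
4 | tris(ammonium) (2E,6E,10E)-geranylgeranyl diphosphate | CC(C)=CCC/C(C)=C/CC/C(C)=C/CC/C(C)=C/COP(=O)([O-])OP(=O)([O-])[O-].[NH4+].[NH4+].[NH4+] | intermediate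
5 | copal-8-ol diphosphate, (13E)-8α-hydroxylabd-13-en-15-yl diphosphate as tris(ammonium) salt, 5S,8R,9R,10S, trans-decalin with H-5 α, CH3-10 β, side chain at C9 β, OH at C8 α (not isolated) | [O-]P(=O)([O-])OP(=O)([O-])OC/C=C(\C)CC[C@@H]1[C@@]2(C)CCCC(C)(C)[C@@H]2CC[C@@]1(C)O.[NH4+].[NH4+].[NH4+] | intermediate
6 | (13E)-labd-13-ene-8α,15-diol, (1R,2R,4aS,8aS)-1-[(3E)-5-hydroxy-3-methylpent-3-en-1-yl]-2,5,5,8a-tetramethyldecahydronaphthalen-2-ol | OC/C=C(\C)CC[C@@H]1[C@@]2(C)CCCC(C)(C)[C@@H]2CC[C@@]1(C)O | intermediate
7 | (13E)-8α-hydroxylabd-13-en-15-yl acetate, (2E)-5-[(1R,2R,4aS,8aS)-2-hydroxy-2,5,5,8a-tetramethyldecahydronaphthalen-1-yl]-3-methylpent-2-en-1-yl acetate | CC(=O)OC/C=C(\C)CC[C@@H]1[C@@]2(C)CCCC(C)(C)[C@@H]2CC[C@@]1(C)O | target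

Total step count: 4
Longest linear sequence: 4 steps (1 → 2 → 4 → 6 → 7)

Steps most likely to fail

1. Step 3 (key step). What may go wrong: slow turnover with substrate inhibition, proton loss from the C8 cation in place of hydration, and non-enzymatic ionisation of the allylic diphosphate. The fallback sets out from 1 and comes back to the route at 6. It forms the same two ring bonds on a C18 ketone with a different cyclase and an internal oxygen terminator, and adds C14 and C15 afterwards.
   - Epoxidation of only the allylic 2,3-alkene of 1 (vanadyl acetylacetonate VO(acac)2, t-BuOOH, CH2Cl2, 0 °C) should give racemic 2,3-epoxygeranylgeraniol F1.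
   - Periodic acid H5IO6 in aqueous THF should cleave it to (5E,9E)-farnesylacetone F2.
   - Squalene–hopene cyclase of Alicyclobacillus acidocaldarius (citrate buffer pH 6, Triton X-100, 50–60 °C) should cyclise F2, with capture of the C8 cation by the ketone oxygen, to the cyclic enol ether sclareol oxide F3.
   - Dilute aqueous HCl in THF at 0 °C should hydrate the enol ether to 8α-hydroxy-14,15-dinorlabdan-13-one F4.
   - Horner–Wadsworth–Emmons olefination (triethyl phosphonoacetate, NaH, THF) should give ethyl (13E)-8α-hydroxylabd-13-en-15-oate F5 after removal of the minor 13Z isomer.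
   - i-Bu2AlH in CH2Cl2 at −78 °C should reduce the ester to diol 6, which enters step 4.

2. Step 2. What may go wrong: elimination or hydrolysis of the allylic chloride under the basic salt, allylic transposition, and loss of the labile diphosphate during cation exchange. The fallback sets out from 1 and comes back at 4, so it also bypasses 2. The alcohol is phosphorylated directly with trichloroacetonitrile and bis(triethylammonium) hydrogen phosphate in MeCN at 20 °C, so that it attacks an activated phosphate imidate instead of serving as the electrophile. Triethylammonium geranylgeranyl hydrogen phosphate F6 should form first and be phosphorylated again in the same flask on renewed addition of the reagents. Cation exchange to the ammonium form and chromatography (i-PrOH/conc. aq NH3/H2O) should give 4.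

3. Step 4. What may go wrong: acetylation of the tertiary C8 hydroxyl on prolonged reaction, or acid-promoted ionisation of the allylic acetate with ring closure by the C8 hydroxyl during work-up. The fallback sets out from 6 and comes back at 7: transesterification with immobilised Candida antarctica lipase B and vinyl acetate in t-BuOMe at 30 °C under neutral conditions, in which only the unhindered primary alcohol should be acylated. This fallback makes no new compound (F0).

Further compounds
F1 | step 3 | racemic 2,3-epoxygeranylgeraniol, trans-epoxide from the 2E-alkene, one enantiomer drawn | CC(C)=CCC/C(C)=C/CC/C(C)=C/CC[C@@]1(C)O[C@@H]1CO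
F2 | step 3 | (5E,9E)-farnesylacetone, (5E,9E)-6,10,14-trimethylpentadeca-5,9,13-trien-2-one | CC(C)=CCC/C(C)=C/CC/C(C)=C/CCC(C)=O
F3 | step 3 | sclareol oxide, 8α,13-epoxy-14,15-dinorlabd-12-ene | CC1=CC[C@@H]2[C@@]3(C)CCCC(C)(C)[C@@H]3CC[C@@]2(C)O1
F4 | step 3 | 8α-hydroxy-14,15-dinorlabdan-13-one | CC(=O)CC[C@@H]1[C@@]2(C)CCCC(C)(C)[C@@H]2CC[C@@]1(C)O
F5 | step 3 | ethyl (13E)-8α-hydroxylabd-13-en-15-oate | CCOC(=O)/C=C(\C)CC[C@@H]1[C@@]2(C)CCCC(C)(C)[C@@H]2CC[C@@]1(C)O
F6 | step 2 | triethylammonium (2E,6E,10E)-geranylgeranyl hydrogen phosphate | CC(C)=CCC/C(C)=C/CC/C(C)=C/CC/C(C)=C/COP(=O)(O)[O-].CC[NH+](CC)CC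
F0 | step 4 | none | none
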